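Read the flask at 10 d, and ask first what share of the reagent charge stands at work in the reaction phase on the way there.

    reagent in the reaction phase ⇌ reagent in the second phase, rate k1*([reagent in the reaction phase] - [reagent in the second phase]/K1) per volume of the first phase (K1 = 1.1, k1 = 0.0234 h⁻¹)
    substrate + reagent in the reaction phase → target (k2 = 0.0454 M⁻¹ h⁻¹)
    target ⇌ product in the second phase, rate k3*([target] - [product in the second phase]/K3) per volume of the first phase (K3 = 5.7, k3 = 1.25 h⁻¹)
    target → decomposed product (k4 = 0.0295 h⁻¹)
    reagent in the reaction phase ⇌ dormant form (K5 = 0.83, k5 = 0.0245 h⁻¹)

substrate 0.38 M; reagent in the second phase 0.456 M; time 10 d; volume of the second phase over the first 2.0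

- amounts and yields of target count product in the second phase too
- in the second phase: reagent in the second phase, product in the second phase; everything else is in the first
- charges count per volume of the first phase; a concentration in a rate is the amount of a species over the volume of its own phase; every rate counts per litre of the first phase
- run time (flask): 10 d

- target and product in the second phase together at 10 d, in percent of the substrate charged
- the change that raises the amount of target and product in the second phase together at 10 d, in percent of the substrate charged most ("none" if none brings more than 2 percentage points) (epsilon / beta / theta / none)
- amount of target and product in the second phase together at 10 d, in percent of the substrate charged, after beta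

- epsilon: doubling the transfer coefficient of step 3, all else as stated
- beta: doubling the amount of reagent in the second phase, all else as stated
- theta: doubling the transfer coefficient of step 1, all else as stated

Substrate is the limiting reagent, 0.38 M against 0.456 M of reagent, so its books must close at the reading: left, target in both phases, decomposed. The first entry needs the reagent's own books, kept as fractions of its charge under second phase, reaction phase, dormant form and consumed. Dormant form follows reaction-phase reagent at the ratio 0.83, because its relaxation half-life of 0.535 d is short against 10 d. Inflow to the reaction phase balances back-transfer plus reaction with substrate.

Round one: book nothing as consumed. Each unit in the second phase then holds 0.262 of a unit in the reaction phase, and the books give 17.7 % of the charge there. Substrate decays pseudo-first-order at that level after a lag of 24.6 h, which leaves 45.4 %.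

Put that back. Take 27.3 % of the substrate as gone by mid-run, so the ratio becomes 0.296 and the lag 27.8 h, short against 10 d. The books now read 14.8 % in the reaction phase, 12.3 % dormant, 50.0 % in the second phase and 22.8 % consumed. That first entry is the working share, the fraction of the reagent charge in the reaction phase at mid-run. It leaves 52.1 % of the substrate.

Target exchanges with the second phase in 0.800 h, faster than its decomposition half-life of 0.98 d. So 8.06 % of the pair stands exposed, and the pair decays at 0.00238 h⁻¹. Made steadily, 76.2 % survives. The books close at 52.1 % left, 36.5 % pair and 11.4 % decomposed.

With the mid-run substrate loss held as it stands, doubled reagent lifts the working level to 34.0 % of the present charge, and a doubled transfer coefficient of step 1 lifts it to 16.7 %. Epsilon changes neither the working share nor the exposed share as reckoned here. So choose beta, at 59.1 %.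

The forecast gives 35.7 %, chooses beta and puts it at 55 %, lower than my figure, holding that “theta helps less than beta”.

The flask gives 35.9 %, with beta best at 55.1 %. At 5.00 d it holds 0.0676 M of reagent in the reaction phase, 14.8 % of the charge, beside the working share of 14.8 %. Carry the working share to the neighbour flask charged with 0.095 M of substrate. Round one there gives 22.5 % and leaves 38.6 %, so 30.7 % has gone by mid-run. Round two gives 21.7 % and leaves 40.3 % of its substrate, and that flask holds 39 % of its substrate at 10.0 d.

The numbers of this flask belong to no real substance; the flask was simulated.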